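**Retrosynthetic overview**

- The lactone C–O bond is made last: the phthalide is opened to an ortho-carboxamido aryl ketone. Asymmetric transfer hydrogenation sets C3, and the new benzylic hydroxyl closes onto the carboxyl derivative, as the chain-bound hydroxy acid would.
- The aryl ketone is cut at its C(=O)–CH2 bond into a 2-formylbenzamide and a terminal alkene (intermolecular hydroacylation), so the two halves meet at the ketone oxidation level without protecting groups.
- The spiroketal is cut to the open-chain 1,7-dihydroxy-4-ketone, assembled in one flask from acetone dimethylhydrazone and two enantiopure epoxides; unmasking the ketone closes both oxolane rings at once.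
- Ring order: both spiroketal rings first (one cascade), lactone ring last. The spiro carbon is thermodynamic and is fixed only in the final step by acid equilibration and separation.

Assumption: the spiro carbon of a 5,5-spiroketal epimerises freely under acid, so every spiroketal compound before the target is carried as the mixture of its two spiro epimers (SMILES left open at that atom; spiroketal numbering O1, C2 chain-bearing, C5 spiro, O6, C7 methyl-bearing; C5'' in the phthalides).

**Route**

Step 1
Reactants: 1 5-bromopent-1-ene; 2 (S)-epichlorohydrin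
Product: 5 (S)-2-(hex-5-en-1-yl)oxirane, via pent-4-enylmagnesium bromide 3 (not isolated), via chlorohydrin 4 (not isolated)
Conditions: Mg, THF, rt; CuI (5 mol %), 2, −40 → −20 °C; then 5 M aq NaOH, rt; distillation
Reagents that add atoms: none
Why: Cu-catalysed Grignard opening of the epoxide at its CH2 terminus gives the chlorohydrin and NaOH closes the new epoxide by intramolecular Williamson displacement of chloride; no bond at the stereocentre is broken and the CIP order is unchanged, so (S)-2 gives (S)-5.

Step 2
Reactants: 6 acetone N,N-dimethylhydrazone; 7 (S)-propylene oxide; 5 (S)-2-(hex-5-en-1-yl)oxirane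
Product: 11 (2S,7S)-2-(hex-5-en-1-yl)-7-methyl-1,6-dioxaspiro[4.4]nonane (both C5 epimers), via hydroxy hydrazone 8 (not isolated), via dihydroxy hydrazone 9 (not isolated), via dihydroxy ketone 10 (not isolated)
Conditions: n-BuLi, THF, −78 → 0 °C; 7, −78 → 0 °C; n-BuLi, −78 → 0 °C; 5, 0 °C → rt; then 2 M HCl, Et2O, rt
Reagents that add atoms: none
Why: Corey–Enders aza-enolate alkylation: the lithiated hydrazone opens each epoxide at its CH2 terminus (the second lithiation occurs at the remaining methyl group), so C2 and C7 carry the untouched epoxide stereocentres, and aqueous acid hydrolyses the hydrazone to the 1,7-dihydroxy-4-ketone, which undergoes double dehydrative spiroketalisation as proposed for the natural chain, giving the spiro carbon as a thermodynamic mixture of about 1:1.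

Step 3
Reactants: 12 2,4-dimethoxybenzoyl chloride
Product: 13 N,N-diethyl-2,4-dimethoxybenzamide
Conditions: Et2NH, 2 M aq NaOH, CH2Cl2, 0 °C → rt
Reagents that add atoms: diethylamine, CCNCC
Why: Schotten–Baumann acylation of the amine by the acid chloride; no stereocentre is involved.

Step 4
Reactants: 13 N,N-diethyl-2,4-dimethoxybenzamide
Product: 15 N,N-diethyl-2-formyl-4,6-dimethoxybenzamide, via aryllithium 14 (not isolated)
Conditions: s-BuLi, TMEDA, THF, −78 °C; DMF, −78 → 0 °C; 1 M HCl
Reagents that add atoms: N,N-dimethylformamide, CN(C)C=O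
Why: Directed ortho-metalation: the tertiary amide is the strongest director on the ring and guides s-BuLi to its only free ortho position in preference to the site between the two methoxy groups, and DMF formylates the aryllithium.

Step 5
Reactants: 15 N,N-diethyl-2-formyl-4,6-dimethoxybenzamide; 11 (2S,7S)-2-(hex-5-en-1-yl)-7-methyl-1,6-dioxaspiro[4.4]nonane (both C5 epimers, 1.5 equiv)
Product: 16 N,N-diethyl-2-{7-[(2S,7S)-7-methyl-1,6-dioxaspiro[4.4]nonan-2-yl]heptanoyl}-4,6-dimethoxybenzamide (both C5 epimers)
Conditions: RhCl(PPh3)3 (5 mol %), 2-amino-3-picoline (40 mol %), PhCO2H (10 mol %), PhNH2 (60 mol %), toluene, 130 °C (sealed tube)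
Reagents that add atoms: none
Why: Chelation-assisted intermolecular hydroacylation (Jun type): 2-amino-3-picoline forms the aldimine in situ, its pyridine nitrogen directs Rh into the aldimine C–H bond, anti-Markovnikov insertion of the terminal alkene gives the linear ketimine, and the water released in the condensation hydrolyses it to the ketone; no stereocentre is formed and the spiroketal is inert.

Step 6
Reactants: 16 N,N-diethyl-2-{7-[(2S,7S)-7-methyl-1,6-dioxaspiro[4.4]nonan-2-yl]heptanoyl}-4,6-dimethoxybenzamide (both C5 epimers)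
Product: 19 (3S)-5,7-dimethoxy-3-{6-[(2S,5S,7S)-7-methyl-1,6-dioxaspiro[4.4]nonan-2-yl]hexyl}-2-benzofuran-1(3H)-one, via hydroxy amide 17 (not isolated), via spiro-epimeric lactone 18 (not isolated)
Conditions: RuCl[(S,S)-TsDPEN](p-cymene) (2 mol %), HCO2H/Et3N (5:2), 40 °C; evaporation; then TsOH·H2O (1.5 equiv), toluene, 80 °C; preparative HPLC
Reagents that add atoms: none
Why: Noyori asymmetric transfer hydrogenation: the (S,S)-TsDPEN–Ru hydride differentiates aryl from alkyl as with acetophenone and gives the (S)-benzylic alcohol 17; TsOH then drives 5-exo-trig lactonisation onto the ortho amide with retention at C3 (the carbinol C–O bond is not broken) and equilibrates the spiro carbon, so lactone 18 forms as an about 1:1 mixture of its two C5'' epimers, from which the (5''S) epimer 19 is separated by preparative HPLC while the remaining fraction of 18 is returned to acid equilibration (TsOH cat., CH2Cl2, rt) and separated again.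

**Compound list**

1 | 5-bromopent-1-ene | C=CCCCBr | starting material
2 | (S)-epichlorohydrin, (S)-2-(chloromethyl)oxirane | ClC[C@@H]1CO1 | starting material
3 | pent-4-en-1-ylmagnesium bromide | C=CCCC[Mg]Br | intermediate
4 | (S)-1-chlorooct-7-en-2-ol (formed as its magnesium alkoxide) | C=CCCCC[C@H](O)CCl | intermediate
5 | (S)-2-(hex-5-en-1-yl)oxirane | C=CCCCC[C@H]1CO1 | intermediate
6 | acetone N,N-dimethylhydrazone | CC(C)=NN(C)C | starting material
7 | (S)-propylene oxide, (S)-2-methyloxirane | C[C@H]1CO1 | starting material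
8 | (S)-5-(2,2-dimethylhydrazinylidene)hexan-2-ol (formed as its lithium alkoxide) | C[C@H](O)CCC(C)=NN(C)C | intermediate
9 | (2S,8S)-5-(2,2-dimethylhydrazinylidene)tetradec-13-ene-2,8-diol (formed as its dilithium alkoxide) | C[C@H](O)CCC(=NN(C)C)CC[C@@H](O)CCCCC=C | intermediate
10 | (2S,8S)-2,8-dihydroxytetradec-13-en-5-one | C[C@H](O)CCC(=O)CC[C@@H](O)CCCCC=C | intermediate
11 | (2S,7S)-2-(hex-5-en-1-yl)-7-methyl-1,6-dioxaspiro[4.4]nonane, both C5 epimers | C=CCCCC[C@H]1CCC2(CC[C@H](C)O2)O1 | intermediate
12 | 2,4-dimethoxybenzoyl chloride | COc1ccc(C(=O)Cl)c(OC)c1 | starting material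
13 | N,N-diethyl-2,4-dimethoxybenzamide | CCN(CC)C(=O)c1ccc(OC)cc1OC | intermediate
14 | N,N-diethyl-2-lithio-4,6-dimethoxybenzamide | CCN(CC)C(=O)c1c([Li])cc(OC)cc1OC | intermediate
15 | N,N-diethyl-2-formyl-4,6-dimethoxybenzamide | CCN(CC)C(=O)c1c(C=O)cc(OC)cc1OC | intermediate
16 | N,N-diethyl-2-{7-[(2S,7S)-7-methyl-1,6-dioxaspiro[4.4]nonan-2-yl]heptanoyl}-4,6-dimethoxybenzamide, both C5 epimers | CCN(CC)C(=O)c1c(OC)cc(OC)cc1C(=O)CCCCCC[C@H]1CCC2(CC[C@H](C)O2)O1 | intermediate
17 | N,N-diethyl-2-{(1S)-1-hydroxy-7-[(2S,7S)-7-methyl-1,6-dioxaspiro[4.4]nonan-2-yl]heptyl}-4,6-dimethoxybenzamide, both C5 epimers | CCN(CC)C(=O)c1c(OC)cc(OC)cc1[C@@H](O)CCCCCC[C@H]1CCC2(CC[C@H](C)O2)O1 | intermediate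
18 | (3S)-5,7-dimethoxy-3-{6-[(2S,7S)-7-methyl-1,6-dioxaspiro[4.4]nonan-2-yl]hexyl}-2-benzofuran-1(3H)-one, both C5'' epimers | COc1cc(OC)c2c(c1)[C@H](CCCCCC[C@H]1CCC3(CC[C@H](C)O3)O1)OC2=O | intermediate
19 | (3S)-5,7-dimethoxy-3-{6-[(2S,5S,7S)-7-methyl-1,6-dioxaspiro[4.4]nonan-2-yl]hexyl}-2-benzofuran-1(3H)-one | COc1cc(OC)c2c(c1)[C@H](CCCCCC[C@H]1CC[C@]3(CC[C@H](C)O3)O1)OC2=O | target

**Step count and risks**

Total steps: 6. Longest linear sequence: 4 steps (steps 1 → 2 → 5 → 6; the arene branch, steps 3 → 4 → 5 → 6, is equally long). Re-equilibration of the recovered fraction of 18 is not counted.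

Where each stereocentre comes from: C7'' from (S)-propylene oxide, C2'' from (S)-epichlorohydrin, C3 from the transfer hydrogenation, C5'' from acid equilibration and HPLC separation in step 6. After separation 19 must be kept free of acid.

The three steps most likely to fail:

Step 5 (hydroacylation). The ortho-carboxamido aldehyde may react sluggishly, decarbonylate, or its imine may attack the neighbouring amide; the alkene may isomerise. The fallback sets out from 11. Cross-metathesis with N-methoxy-N-methylacrylamide (second-generation Grubbs catalyst RuCl2(=CHPh)(PCy3)(H2IMes), CH2Cl2, 40 °C) gives (E)-N-methoxy-N-methyl-7-[(2S,7S)-7-methyl-1,6-dioxaspiro[4.4]nonan-2-yl]hept-2-enamide F1. Hydrogenation (H2, 10 % Pd/C, EtOAc) gives N-methoxy-N-methyl-7-[(2S,7S)-7-methyl-1,6-dioxaspiro[4.4]nonan-2-yl]heptanamide F2. Addition of aryllithium 14 (made from 13 as in step 4) to F2 in THF at −78 °C gives keto amide 16, where the route is rejoined.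

Step 6 (reduction, lactonisation, spiro equilibration). The ketone sits next to a twisted, bulky amide, so rate or enantioselectivity of the transfer hydrogenation may be insufficient. The about 1:1 spiro ratio is inherent to 5,5-spiroketals and makes HPLC separation and re-equilibration unavoidable in either case. The fallback sets C3 in a C–C bond-forming union instead of a C=O reduction and bypasses 16. It sets out from 11: hydroboration with Et2BH gives diethyl{6-[(2S,7S)-7-methyl-1,6-dioxaspiro[4.4]nonan-2-yl]hexyl}borane F3. Boron–zinc exchange with neat Et2Zn and evaporation of the volatiles gives bis{6-[(2S,7S)-7-methyl-1,6-dioxaspiro[4.4]nonan-2-yl]hexyl}zinc F4. Addition of F4 to aldehyde 15 with Ti(OiPr)4 and (1R,2R)-N,N'-bis(trifluoromethanesulfonyl)cyclohexane-1,2-diamine (8 mol %) in toluene at −20 °C, the ligand enantiomer that gives (S)-carbinols from aryl aldehydes, leads after 1 M HCl work-up to hydroxy amide 17. From 17 the TsOH lactonisation, equilibration and HPLC of step 6 follow unchanged.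

Step 2 (three-component coupling). The second metalation and epoxide opening take place in the presence of a lithium alkoxide and may be slow or give the regioisomeric aza-enolate. The fallback reverses the polarity and sets out from 5. Opening with PhSCH2Li (thioanisole, n-BuLi, DABCO, THF, 0 °C) gives (S)-1-(phenylsulfanyl)non-8-en-3-ol F5. Deprotonation with n-BuLi and reductive lithiation with lithium 4,4'-di-tert-butylbiphenylide (THF, −78 °C) gives lithium (R)-1-lithionon-8-en-3-olate F6 (same spatial arrangement as F5; only the CIP order changes). F6 is added to commercial (S)-γ-valerolactone at −78 °C, and work-up with 2 M HCl gives dihydroxy ketone 10, which closes to spiroketal 11 in the same flask.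

**Further compounds**

F1 | step 5 | (E)-N-methoxy-N-methyl-7-[(2S,7S)-7-methyl-1,6-dioxaspiro[4.4]nonan-2-yl]hept-2-enamide, both C5 epimers | CON(C)C(=O)/C=C/CCCC[C@H]1CCC2(CC[C@H](C)O2)O1
F2 | step 5 | N-methoxy-N-methyl-7-[(2S,7S)-7-methyl-1,6-dioxaspiro[4.4]nonan-2-yl]heptanamide, both C5 epimers | CON(C)C(=O)CCCCCC[C@H]1CCC2(CC[C@H](C)O2)O1
F3 | step 6 | diethyl{6-[(2S,7S)-7-methyl-1,6-dioxaspiro[4.4]nonan-2-yl]hexyl}borane, both C5 epimers | CCB(CC)CCCCCC[C@H]1CCC2(CC[C@H](C)O2)O1
F4 | step 6 | bis{6-[(2S,7S)-7-methyl-1,6-dioxaspiro[4.4]nonan-2-yl]hexyl}zinc, C5 epimers | C(CCCCC[C@H]1CCC2(CC[C@H](C)O2)O1)[Zn]CCCCCC[C@H]1CCC2(CC[C@H](C)O2)O1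
F5 | step 2 | (S)-1-(phenylsulfanyl)non-8-en-3-ol | C=CCCCC[C@H](O)CCSc1ccccc1
F6 | step 2 | lithium (R)-1-lithionon-8-en-3-olate | C=CCCCC[C@H](O[Li])CC[Li]
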